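**Strategy**

Ring C of the target is a pyranone whose C3 carries an oxygen right beside the O1–C2 bond. It is therefore opened across O1–C2 to an aryl ynone in which the two alkyne carbons become C2 and C3. In one operation, iodine monochloride closes ring C through the ring-A ether oxygen on C8a (the one next to the C8 methoxy group) and puts iodine on C3, the handle later exchanged for methoxy. The cyclization precursor is a 2,6-dioxygenated aroyl alkyne: ortho to the ketone, ring A bears one benzyl ether (future O1) and one acetate (future O5, not nucleophilic), and the alkyne ends in benzyl-protected ring B.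

Key step: step 13

Remarks on the design:
- Ring B is carried as benzyl ethers, not esters. An ester on O2' would be cleaved under the basic copper conditions of step 14, and the freed 2'-phenoxide would displace the C3 iodide intramolecularly to give a benzofuro[3,2-b]chromenone.
- The symmetric ring-A phenol is made by Baeyer–Villiger oxidation of an aldehyde, not by C–H borylation of a benzyl-protected arene, because the phenyl C–H bonds of the benzyl groups would be borylated competitively.
- Assumption: the starting materials of steps 1 and 8 are catalogue chemicals.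

**Route**

Step 1
Reactants: 1 methyl 3,5-dihydroxy-4-methoxybenzoate
Product: 2 methyl 3,5-bis(benzyloxy)-4-methoxybenzoate
Conditions: BnBr (2.4 equiv), K2CO3, DMF, 60 °C
Reagents that add atoms: benzyl bromide, BrCc1ccccc1
Why: Williamson ether synthesis, in which both phenoxides formed by K2CO3 are alkylated by benzyl bromide while the methyl ester is untouched.

Step 2
Reactants: 2 methyl 3,5-bis(benzyloxy)-4-methoxybenzoate
Product: 3 [3,5-bis(benzyloxy)-4-methoxyphenyl]methanol
Conditions: LiAlH4, THF, 0 °C to rt
Reagents that add atoms: none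
Why: Hydride reduction of the ester to the primary benzylic alcohol, to which aryl benzyl and methyl ethers are inert.

Step 3
Reactants: 3 [3,5-bis(benzyloxy)-4-methoxyphenyl]methanol
Product: 4 3,5-bis(benzyloxy)-4-methoxybenzaldehyde
Conditions: activated MnO2, CH2Cl2, rt
Reagents that add atoms: none
Why: Selective MnO2 oxidation of a benzylic alcohol, which stops at the aldehyde.

Step 4
Reactants: 4 3,5-bis(benzyloxy)-4-methoxybenzaldehyde
Product: 6 3,5-bis(benzyloxy)-4-methoxyphenol, via aryl formate 5 (not isolated)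
Conditions: mCPBA, CH2Cl2, 0 °C to rt; then K2CO3 (cat.), MeOH, rt
Reagents that add atoms: 3-chloroperoxybenzoic acid, OOC(=O)c1cccc(Cl)c1
Why: Baeyer–Villiger (Dakin-type) oxidation, in which the electron-rich trialkoxyaryl group migrates in the Criegee intermediate to give the aryl formate, which mild methanolysis converts to the C2-symmetric phenol.

Step 5
Reactants: 6 3,5-bis(benzyloxy)-4-methoxyphenol
Product: 7 2,4-bis(benzyloxy)-6-hydroxy-3-methoxybenzaldehyde
Conditions: MgCl2, Et3N, paraformaldehyde, MeCN, reflux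
Reagents that add atoms: paraformaldehyde (formaldehyde), C=O
Why: Magnesium-mediated ortho-formylation of a phenol (Casnati–Skattebøl reaction), in which the magnesium phenoxide directs formaldehyde to the ortho carbon (the two ortho positions are equivalent by symmetry and the para position is blocked) and a second equivalent of formaldehyde takes up hydride to give the salicylaldehyde.

Step 6
Reactants: 7 2,4-bis(benzyloxy)-6-hydroxy-3-methoxybenzaldehyde
Product: 8 3,5-bis(benzyloxy)-2-formyl-4-methoxyphenyl acetate
Conditions: Ac2O, pyridine, DMAP (cat.), CH2Cl2, 0 °C to rt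
Reagents that add atoms: acetic anhydride, CC(=O)OC(C)=O
Why: Base-catalysed O-acetylation of the phenol, which turns the future O5 into an ester oxygen that cannot take part in the later ring closure.

Step 7
Reactants: 8 3,5-bis(benzyloxy)-2-formyl-4-methoxyphenyl acetate
Product: 9 6-(acetyloxy)-2,4-bis(benzyloxy)-3-methoxybenzoic acid
Conditions: NaClO2, NaH2PO4, 2-methyl-2-butene, t-BuOH/H2O, rt
Reagents that add atoms: sodium chlorite, [Na+].[O-]Cl=O
Why: Pinnick oxidation, in which chlorous acid converts the aldehyde to the acid at about pH 4, where the aryl acetate and benzyl ethers survive, and 2-methyl-2-butene traps hypochlorous acid before it can chlorinate the electron-rich ring.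

Step 8
Reactants: 10 2,4-bis(benzyloxy)benzaldehyde
Product: 12 2,4-bis(benzyloxy)phenol, via aryl formate 11 (not isolated)
Conditions: mCPBA, CH2Cl2, 0 °C to rt; then K2CO3 (cat.), MeOH, rt
Reagents that add atoms: 3-chloroperoxybenzoic acid, OOC(=O)c1cccc(Cl)c1
Why: Baeyer–Villiger (Dakin-type) oxidation, in which the ortho,para-dialkoxyaryl group migrates readily and the formate is methanolysed to the phenol.

Step 9
Reactants: 12 2,4-bis(benzyloxy)phenol
Product: 13 2,4-bis(benzyloxy)-1-methoxybenzene
Conditions: MeI, K2CO3, acetone, reflux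
Reagents that add atoms: iodomethane, CI
Why: Williamson O-methylation of the only free phenol.

Step 10
Reactants: 13 2,4-bis(benzyloxy)-1-methoxybenzene
Product: 15 2,4-bis(benzyloxy)-5-methoxybenzaldehyde, via iminium salt 14 (not isolated)
Conditions: POCl3, DMF, 0 °C to 65 °C; then H2O (ice), neutralization
Reagents that add atoms: N,N-dimethylformamide, CN(C)C=O; water, O
Why: Vilsmeier–Haack formylation, which should occur at C5, the only unhindered carbon that is ortho to one benzyloxy group and para to the other (C3 lies between two ethers and C6 is activated by the methoxy group alone), as 1,2,4-trialkoxybenzenes generally behave.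

Step 11
Reactants: 15 2,4-bis(benzyloxy)-5-methoxybenzaldehyde
Product: 16 1,5-bis(benzyloxy)-2-ethynyl-4-methoxybenzene
Conditions: dimethyl (1-diazo-2-oxopropyl)phosphonate, K2CO3, MeOH/THF, rt
Reagents that add atoms: dimethyl (1-diazo-2-oxopropyl)phosphonate, CC(=O)C(=[N+]=[N-])P(=O)(OC)OC
Why: Seyferth–Gilbert homologation in its Ohira–Bestmann form, in which methoxide deacetylates the reagent, the diazophosphonate anion olefinates the aldehyde, and loss of N2 with a 1,2-hydrogen shift gives the terminal alkyne under conditions harmless to the ethers.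

Step 12
Reactants: 9 6-(acetyloxy)-2,4-bis(benzyloxy)-3-methoxybenzoic acid; 16 1,5-bis(benzyloxy)-2-ethynyl-4-methoxybenzene
Product: 18 3,5-bis(benzyloxy)-2-{3-[2,4-bis(benzyloxy)-5-methoxyphenyl]prop-2-ynoyl}-4-methoxyphenyl acetate, via acid chloride 17 (not isolated)
Conditions: (COCl)2, DMF (cat.), CH2Cl2, 0 °C to rt, evaporate; then 16, PdCl2(PPh3)2 (2 mol%), CuI (4 mol%), Et3N, THF, rt
Reagents that add atoms: none
Why: Acyl Sonogashira coupling, in which the acid chloride adds oxidatively to zerovalent palladium generated from PdCl2(PPh3)2, the copper acetylide of 16 transmetalates and reductive elimination gives the ynone, while Et3N at room temperature leaves the aryl acetate intact.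

Step 13
Reactants: 18 3,5-bis(benzyloxy)-2-{3-[2,4-bis(benzyloxy)-5-methoxyphenyl]prop-2-ynoyl}-4-methoxyphenyl acetate
Product: 19 7-(benzyloxy)-2-[2,4-bis(benzyloxy)-5-methoxyphenyl]-3-iodo-8-methoxy-4-oxo-4H-chromen-5-yl acetate
Conditions: ICl (1.2 equiv, 1 M in CH2Cl2), CH2Cl2, −78 °C; aq Na2S2O3 quench
Reagents that add atoms: iodine monochloride, ClI
Why: ICl delivers I+ to the ynone alkyne, the polarised iodonium ion is opened anti to iodine at the carbon β to the ketone by a lone pair of the benzyl ether oxygen ortho to the carbonyl, and chloride then removes the benzyl group from the resulting oxonium ion as benzyl chloride to leave the neutral 3-iodochromone. The closest known reaction type is the ICl-induced cyclization of 2-alkoxyaryl alkynones to 3-iodochromones. The pyranone ring closes in the 6-endo-dig mode, forming O1–C2 and C3–I, and no stereocentre is created. Site selectivity on ring A is secured by the acetate: the other oxygen ortho to the ketone is acylated, so its lone pairs are tied up in the ester and only the benzyl ether flanked by the C8 methoxy group can become O1. Chemoselectivity against ring B is secured by the ynone polarisation, since the 2'-benzyloxy oxygen could only reach the α-carbon in a 5-endo-dig closure that would place positive charge next to the carbonyl, whereas attack at the β-carbon is stabilised by the 2',4'-dioxygenated aryl group. Iodination of the electron-rich rings is held back by working at −78 °C with only a small excess of ICl.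

Step 14
Reactants: 19 7-(benzyloxy)-2-[2,4-bis(benzyloxy)-5-methoxyphenyl]-3-iodo-8-methoxy-4-oxo-4H-chromen-5-yl acetate
Product: 21 7-(benzyloxy)-2-[2,4-bis(benzyloxy)-5-methoxyphenyl]-5-hydroxy-3,8-dimethoxy-4H-chromen-4-one, via 5-hydroxy-3-iodoflavone 20 (not isolated)
Conditions: Cs2CO3 (3 equiv), MeOH, rt; then CuI (0.5 equiv), 3,4,7,8-tetramethyl-1,10-phenanthroline (1 equiv), MeOH/toluene, 85 °C, sealed tube
Reagents that add atoms: methanol, CO
Why: Methanolysis of the aryl acetate followed by Ullmann-type copper-catalysed C–O coupling of the C3 iodide with methanol, in which O2' and O4' stay benzylated so that no phenoxide can attack C3 intramolecularly and the 5-phenoxide lowers the electrophilicity of C2 toward conjugate addition of methoxide.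

Step 15
Reactants: 21 7-(benzyloxy)-2-[2,4-bis(benzyloxy)-5-methoxyphenyl]-5-hydroxy-3,8-dimethoxy-4H-chromen-4-one
Product: 22 5,7-dihydroxy-2-(2,4-dihydroxy-5-methoxyphenyl)-3,8-dimethoxy-4H-chromen-4-one (5,7,2',4'-tetrahydroxy-3,8,5'-trimethoxyflavone)
Conditions: H2 (1 atm), 10% Pd/C, EtOAc/MeOH, rt
Reagents that add atoms: none
Why: Catalytic hydrogenolysis cleaves the three benzyl ethers at their benzylic C–O bonds, whereas the aryl methyl ethers and the tetrasubstituted, vinylogous-ester C2=C3 bond of the chromone are inert at one atmosphere and room temperature.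

**Compound list**

1 | methyl 3,5-dihydroxy-4-methoxybenzoate | COC(=O)c1cc(O)c(OC)c(O)c1 | starting material
2 | methyl 3,5-bis(benzyloxy)-4-methoxybenzoate | COC(=O)c1cc(OCc2ccccc2)c(OC)c(OCc2ccccc2)c1 | intermediate
3 | [3,5-bis(benzyloxy)-4-methoxyphenyl]methanol | OCc1cc(OCc2ccccc2)c(OC)c(OCc2ccccc2)c1 | intermediate
4 | 3,5-bis(benzyloxy)-4-methoxybenzaldehyde | O=Cc1cc(OCc2ccccc2)c(OC)c(OCc2ccccc2)c1 | intermediate
5 | 3,5-bis(benzyloxy)-4-methoxyphenyl formate | O=COc1cc(OCc2ccccc2)c(OC)c(OCc2ccccc2)c1 | intermediate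
6 | 3,5-bis(benzyloxy)-4-methoxyphenol | Oc1cc(OCc2ccccc2)c(OC)c(OCc2ccccc2)c1 | intermediate
7 | 2,4-bis(benzyloxy)-6-hydroxy-3-methoxybenzaldehyde | O=Cc1c(O)cc(OCc2ccccc2)c(OC)c1OCc1ccccc1 | intermediate
8 | 3,5-bis(benzyloxy)-2-formyl-4-methoxyphenyl acetate | CC(=O)Oc1cc(OCc2ccccc2)c(OC)c(OCc2ccccc2)c1C=O | intermediate
9 | 6-(acetyloxy)-2,4-bis(benzyloxy)-3-methoxybenzoic acid | CC(=O)Oc1cc(OCc2ccccc2)c(OC)c(OCc2ccccc2)c1C(=O)O | intermediate
10 | 2,4-bis(benzyloxy)benzaldehyde | O=Cc1ccc(OCc2ccccc2)cc1OCc1ccccc1 | starting material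
11 | 2,4-bis(benzyloxy)phenyl formate | O=COc1ccc(OCc2ccccc2)cc1OCc1ccccc1 | intermediate
12 | 2,4-bis(benzyloxy)phenol | Oc1ccc(OCc2ccccc2)cc1OCc1ccccc1 | intermediate
13 | 2,4-bis(benzyloxy)-1-methoxybenzene | COc1ccc(OCc2ccccc2)cc1OCc1ccccc1 | intermediate
14 | {[2,4-bis(benzyloxy)-5-methoxyphenyl]methylidene}dimethylazanium dichlorophosphate | C[N+](C)=Cc1cc(OC)c(OCc2ccccc2)cc1OCc1ccccc1.[O-]P(=O)(Cl)Cl | intermediate
15 | 2,4-bis(benzyloxy)-5-methoxybenzaldehyde | O=Cc1cc(OC)c(OCc2ccccc2)cc1OCc1ccccc1 | intermediate
16 | 1,5-bis(benzyloxy)-2-ethynyl-4-methoxybenzene | C#Cc1cc(OC)c(OCc2ccccc2)cc1OCc1ccccc1 | intermediate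
17 | 6-(acetyloxy)-2,4-bis(benzyloxy)-3-methoxybenzoyl chloride | CC(=O)Oc1cc(OCc2ccccc2)c(OC)c(OCc2ccccc2)c1C(Cl)=O | intermediate
18 | 3,5-bis(benzyloxy)-2-{3-[2,4-bis(benzyloxy)-5-methoxyphenyl]prop-2-ynoyl}-4-methoxyphenyl acetate | COc1cc(C#CC(=O)c2c(OC(C)=O)cc(OCc3ccccc3)c(OC)c2OCc2ccccc2)c(OCc2ccccc2)cc1OCc1ccccc1 | intermediate
19 | 7-(benzyloxy)-2-[2,4-bis(benzyloxy)-5-methoxyphenyl]-3-iodo-8-methoxy-4-oxo-4H-chromen-5-yl acetate | COc1cc(-c2oc3c(OC)c(OCc4ccccc4)cc(OC(C)=O)c3c(=O)c2I)c(OCc2ccccc2)cc1OCc1ccccc1 | intermediate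
20 | 7-(benzyloxy)-2-[2,4-bis(benzyloxy)-5-methoxyphenyl]-5-hydroxy-3-iodo-8-methoxy-4H-chromen-4-one | COc1cc(-c2oc3c(OC)c(OCc4ccccc4)cc(O)c3c(=O)c2I)c(OCc2ccccc2)cc1OCc1ccccc1 | intermediate
21 | 7-(benzyloxy)-2-[2,4-bis(benzyloxy)-5-methoxyphenyl]-5-hydroxy-3,8-dimethoxy-4H-chromen-4-one | COc1cc(-c2oc3c(OC)c(OCc4ccccc4)cc(O)c3c(=O)c2OC)c(OCc2ccccc2)cc1OCc1ccccc1 | intermediate
22 | 5,7-dihydroxy-2-(2,4-dihydroxy-5-methoxyphenyl)-3,8-dimethoxy-4H-chromen-4-one | COc1cc(-c2oc3c(OC)c(O)cc(O)c3c(=O)c2OC)c(O)cc1O | target

**Step count and risks**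

Total step count: 15. Longest linear sequence: 11 steps (steps 1–7 and 12–15, from compound 1); the ring-B branch (steps 8–11) has 4 steps.

Steps most likely to fail:

1. Step 13 (key step). Electrophilic iodination of the electron-rich rings (C6 of ring A, C3' of ring B) may compete with activation of the alkyne. Iodine monochloride may also simply add across the triple bond without ring closure, or part of the material may close through O2'. Fallback, setting out from 18 and returning at 19: chelation-directed cleavage of the benzyl ether ortho to the ketone with BCl3 (1.1 equiv, CH2Cl2, −78 °C) should give the hydroxy ynone 5-(benzyloxy)-2-{3-[2,4-bis(benzyloxy)-5-methoxyphenyl]prop-2-ynoyl}-3-hydroxy-4-methoxyphenyl acetate F1. Catalytic TfOH in CH2Cl2 should then add the free phenol to the β-carbon of the ynone (6-endo-dig cycloisomerization) to give the 3-unsubstituted flavone 7-(benzyloxy)-2-[2,4-bis(benzyloxy)-5-methoxyphenyl]-8-methoxy-4-oxo-4H-chromen-5-yl acetate F2. Iodination of F2 at C3 with I2 and (NH4)2Ce(NO3)6 in MeCN returns to 19. The ring is still closed through the oxygen next to the C8 methoxy group, but without an iodonium ion in the presence of the ether-rich arenes during ring closure.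

2. Step 14. Hydrodeiodination at C3 may occur, or methoxide may add at C2 with opening of the pyranone and reclosure to an aurone-type skeleton. The copper may also be sequestered by the 5-hydroxy-4-keto chelate so that the coupling stalls. Fallback, setting out from 19 and returning at 21: Miyaura borylation (B2pin2, PdCl2(dppf), KOAc, dioxane, 80 °C) should give the boronate 7-(benzyloxy)-2-[2,4-bis(benzyloxy)-5-methoxyphenyl]-8-methoxy-4-oxo-3-(4,4,5,5-tetramethyl-1,3,2-dioxaborolan-2-yl)-4H-chromen-5-yl acetate F3. Oxidation with H2O2 and aqueous NaOH in THF at 0 °C converts C–B into C–OH and saponifies the 5-acetate, giving the flavonol 7-(benzyloxy)-2-[2,4-bis(benzyloxy)-5-methoxyphenyl]-3,5-dihydroxy-8-methoxy-4H-chromen-4-one F4. Methylation with MeI (1.1 equiv) and K2CO3 in acetone should take place at the 3-hydroxyl only, because the 5-hydroxyl is locked in a hydrogen bond to the C4 carbonyl, and gives 21.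

3. Step 12. Oxidative addition and transmetalation at the doubly ortho-substituted aroyl chloride may be slow, so that copper-mediated oxidative dimerization of the alkyne or amine-induced loss of the acetate takes over. Fallback, setting out from 16 and 17 and returning at 18: deprotonation of 16 with n-BuLi (THF, −78 °C) and quenching with Bu3SnCl should give tributyl{[2,4-bis(benzyloxy)-5-methoxyphenyl]ethynyl}stannane F5. Stille-type acylation of F5 with acid chloride 17 (PdCl2(PPh3)2 cat., 1,2-dichloroethane, 70 °C) then gives 18 with neither amine nor copper acetylide present.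

Further compounds

F1 | step 13 | 5-(benzyloxy)-2-{3-[2,4-bis(benzyloxy)-5-methoxyphenyl]prop-2-ynoyl}-3-hydroxy-4-methoxyphenyl acetate | COc1cc(C#CC(=O)c2c(OC(C)=O)cc(OCc3ccccc3)c(OC)c2O)c(OCc2ccccc2)cc1OCc1ccccc1
F2 | step 13 | 7-(benzyloxy)-2-[2,4-bis(benzyloxy)-5-methoxyphenyl]-8-methoxy-4-oxo-4H-chromen-5-yl acetate | COc1cc(-c2cc(=O)c3c(OC(C)=O)cc(OCc4ccccc4)c(OC)c3o2)c(OCc2ccccc2)cc1OCc1ccccc1
F3 | step 14 | 7-(benzyloxy)-2-[2,4-bis(benzyloxy)-5-methoxyphenyl]-8-methoxy-4-oxo-3-(4,4,5,5-tetramethyl-1,3,2-dioxaborolan-2-yl)-4H-chromen-5-yl acetate | COc1cc(-c2oc3c(OC)c(OCc4ccccc4)cc(OC(C)=O)c3c(=O)c2B2OC(C)(C)C(C)(C)O2)c(OCc2ccccc2)cc1OCc1ccccc1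
F4 | step 14 | 7-(benzyloxy)-2-[2,4-bis(benzyloxy)-5-methoxyphenyl]-3,5-dihydroxy-8-methoxy-4H-chromen-4-one | COc1cc(-c2oc3c(OC)c(OCc4ccccc4)cc(O)c3c(=O)c2O)c(OCc2ccccc2)cc1OCc1ccccc1
F5 | step 12 | tributyl{[2,4-bis(benzyloxy)-5-methoxyphenyl]ethynyl}stannane | CCCC[Sn](CCCC)(CCCC)C#Cc1cc(OC)c(OCc2ccccc2)cc1OCc1ccccc1
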